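Both C4'=C5' double bonds are cut back to two molecules of acetaldehyde and a bis(dialdehyde) ester of the protected cyclopentane core. The key step uses the fact that C3' of each acyl chain carries two identical CH2CHO arms next to the C2'H2–C1' ester arm, remote from the stereocentres of the five-membered core ring. A chiral secondary amine condenses one arm of each chain with acetaldehyde, so that both E-enals and both C3' stereocentres arise in one operation and no ring is formed. Its precursor, tetra-aldehyde 16, carries two 3-(2-oxoethyl)-5-oxopentanoyl groups on the primary and the secondary oxygen of the acetonide-protected core and comes from ozonolysis of a bis(cyclopent-3-enylacetate).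

Key step: step 11

Chain numbering: C1' ester carbonyl, C2' CH2, C3' branching CH, C4'=C5' the ethylidene alkene (C4' bears CHO), C6' CH3.

Assumption: one enantiomer of the catalyst is taken to favour the arm that leads to 3'S; the sense would be settled on a one-chain model ester.

Remark on the structures: target 19, precursor 16 and product 18 are mutually consistent (core 1S,2R,3R,5R in cyclopentylmethyl numbering, all four ring substituents alternating trans; chains 3'S,4'E) and are used unchanged. Because the core is chiral, the two CH2CHO arms on each C3' are strictly diastereotopic, so a wrong-arm product is a diastereomer of 18 and can in principle be separated from it.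

Remark on the precursor: the acetonide is kept through the key step so that no free hydroxyl can form hemiacetals with the four aldehydes. Each dialdehyde stays masked as a cyclopentene until the step before, and 16 is made immediately before use and not stored.

Remark on stoichiometry: step 9 takes up two molecules of acid 13 and step 11 two molecules of acetaldehyde 17, one per hydroxyl and one per acyl chain respectively; step 11 releases two molecules of water.

Step 1
Reactants: 1 cis-cyclopent-4-ene-1,3-diyl diacetate (meso)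
Product: 2 (1R,4S)-4-hydroxycyclopent-2-en-1-yl acetate
Conditions: electric eel acetylcholinesterase, aqueous NaH2PO4/Na2HPO4 buffer (pH 7), rt
Reagents that add atoms: none
Why: Enzymatic desymmetrisation (enantiotopic ester hydrolysis): the esterase cleaves only the acetate on the (S)-configured carbon of the meso diester, which leaves the (1R)-acetate and so fixes the absolute configuration of the core.

Step 2
Reactants: 2 (1R,4S)-4-hydroxycyclopent-2-en-1-yl acetate; 3 dimethyl malonate
Product: 4 dimethyl 2-[(1R,4S)-4-hydroxycyclopent-2-en-1-yl]propanedioate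
Conditions: NaH, THF, 0 °C; Pd(PPh3)4 (cat.), rt → 50 °C
Reagents that add atoms: none
Why: Tsuji–Trost allylic alkylation: zerovalent palladium ionises the acetate with inversion and the malonate attacks the allyl complex anti to the metal at the terminus remote from the hydroxyl, so the C–C bond forms with net retention, cis-1,4 to OH.

Step 3
Reactants: 4 dimethyl 2-[(1R,4S)-4-hydroxycyclopent-2-en-1-yl]propanedioate
Product: 5 2-[(1R,4S)-4-hydroxycyclopent-2-en-1-yl]propane-1,3-diol
Conditions: LiAlH4, THF, 0 °C → rt; aqueous NaOH work-up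
Reagents that add atoms: none
Why: Reduction of both ester groups with LiAlH4 to the 1,3-diol, a standard hydride reduction that touches neither the isolated alkene nor the two stereocentres.

Step 4
Reactants: 5 2-[(1R,4S)-4-hydroxycyclopent-2-en-1-yl]propane-1,3-diol
Product: 6 (1S,4R)-4-(2,2-dimethyl-1,3-dioxan-5-yl)cyclopent-2-en-1-ol
Conditions: 2,2-dimethoxypropane, pyridinium p-toluenesulfonate (cat.), acetone, rt
Reagents that add atoms: 2,2-dimethoxypropane, COC(C)(C)OC
Why: Acid-catalysed transketalisation (acetonide formation): only the 1,3-diol can close a cyclic ketal, the six-membered 1,3-dioxane, so the ring hydroxyl stays free.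

Step 5
Reactants: 6 (1S,4R)-4-(2,2-dimethyl-1,3-dioxan-5-yl)cyclopent-2-en-1-ol
Product: 7 (4R)-4-(2,2-dimethyl-1,3-dioxan-5-yl)cyclopent-2-en-1-one
Conditions: MnO2, CH2Cl2, rt
Reagents that add atoms: none
Why: Oxidation of the allylic alcohol with MnO2, a neutral heterogeneous oxidation that leaves the ketal intact and offers no base to epimerise the γ-stereocentre C4.

Step 6
Reactants: 7 (4R)-4-(2,2-dimethyl-1,3-dioxan-5-yl)cyclopent-2-en-1-one
Product: 9 (2R,3S,4R)-4-(2,2-dimethyl-1,3-dioxan-5-yl)-3-ethenyl-2-methylcyclopentan-1-one, via bromomagnesium enolate 8 (not isolated)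
Conditions: CH2=CHMgBr, CuBr·SMe2 (20 mol %), THF, −78 → −40 °C; then MeI, HMPA, −40 → 0 °C
Reagents that add atoms: vinylmagnesium bromide, C=C[Mg]Br; iodomethane, CI
Why: Copper-catalysed conjugate addition followed by enolate alkylation: the vinyl group adds to C3 anti to the dioxanyl group on C4 and the regiodefined enolate is methylated at C2 anti to the new vinyl group, which should give the all-trans, thermodynamically preferred ketone.

Step 7
Reactants: 9 (2R,3S,4R)-4-(2,2-dimethyl-1,3-dioxan-5-yl)-3-ethenyl-2-methylcyclopentan-1-one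
Product: 10 (1S,2R,3S,4R)-4-(2,2-dimethyl-1,3-dioxan-5-yl)-3-ethenyl-2-methylcyclopentan-1-ol
Conditions: LiBH(s-Bu)3, THF, −78 °C; then NaOH, H2O2, 0 °C
Reagents that add atoms: none
Why: Ketone reduction with a bulky trialkylborohydride: hydride is delivered to the carbonyl face anti to the adjacent methyl group, so the hydroxyl should end cis to CH3, which is the C1 epimer of the core alcohol and is inverted in step 9.

Step 8
Reactants: 10 (1S,2R,3S,4R)-4-(2,2-dimethyl-1,3-dioxan-5-yl)-3-ethenyl-2-methylcyclopentan-1-ol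
Product: 12 (1S,2R,3S,4R)-4-(2,2-dimethyl-1,3-dioxan-5-yl)-3-(hydroxymethyl)-2-methylcyclopentan-1-ol, via ozonide 11 (not isolated)
Conditions: O3, CH2Cl2, −78 °C; then NaBH4, MeOH, −78 °C → rt
Reagents that add atoms: ozone, [O-][O+]=O
Why: Ozonolysis with reductive NaBH4 work-up turns the vinyl group into CH2OH without touching the ring stereocentres, the ketal and the secondary alcohol being inert to ozone.

Step 9
Reactants: 12 (1S,2R,3S,4R)-4-(2,2-dimethyl-1,3-dioxan-5-yl)-3-(hydroxymethyl)-2-methylcyclopentan-1-ol; 13 2-(cyclopent-3-en-1-yl)acetic acid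
Product: 14 [(1S,2R,3R,5R)-3-{[2-(cyclopent-3-en-1-yl)acetyl]oxy}-5-(2,2-dimethyl-1,3-dioxan-5-yl)-2-methylcyclopentyl]methyl 2-(cyclopent-3-en-1-yl)acetate
Conditions: 13 (3 equiv), PPh3, DIAD, THF, 0 °C → rt
Reagents that add atoms: none
Why: Double Mitsunobu esterification: the primary alkoxyphosphonium ion is displaced by the carboxylate without stereochemical consequence and the secondary one by SN2 with inversion, which turns the cis OH/CH3 arrangement into the required trans one.

Step 10
Reactants: 14 [(1S,2R,3R,5R)-3-{[2-(cyclopent-3-en-1-yl)acetyl]oxy}-5-(2,2-dimethyl-1,3-dioxan-5-yl)-2-methylcyclopentyl]methyl 2-(cyclopent-3-en-1-yl)acetate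
Product: 16 [(1S,2R,3R,5R)-5-(2,2-dimethyl-1,3-dioxan-5-yl)-2-methyl-3-{[5-oxo-3-(2-oxoethyl)pentanoyl]oxy}cyclopentyl]methyl 5-oxo-3-(2-oxoethyl)pentanoate, via bis-ozonide 15 (not isolated)
Conditions: O3, CH2Cl2, −78 °C; then PPh3, −78 °C → rt; used at once
Reagents that add atoms: ozone, [O-][O+]=O
Why: Ozonolysis with reductive PPh3 work-up: the two ring alkenes are the only oxidisable sites, and each cyclopentene opens to a 3-substituted pentanedial without creating a stereocentre.

Step 11
Reactants: 16 [(1S,2R,3R,5R)-5-(2,2-dimethyl-1,3-dioxan-5-yl)-2-methyl-3-{[5-oxo-3-(2-oxoethyl)pentanoyl]oxy}cyclopentyl]methyl 5-oxo-3-(2-oxoethyl)pentanoate; 17 acetaldehyde (2 equiv, one per acyl chain)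
Product: 18 [(1S,2R,3R,5R)-5-(2,2-dimethyl-1,3-dioxan-5-yl)-3-{[(3S,4E)-4-formyl-3-(2-oxoethyl)hex-4-enoyl]oxy}-2-methylcyclopentyl]methyl (3S,4E)-4-formyl-3-(2-oxoethyl)hex-4-enoate
Conditions: 17 (2.5 equiv) added by syringe pump, 2-[diphenyl(trimethylsilyloxy)methyl]pyrrolidine (20 mol %, the antipode that gives 3'S), 4-(dimethylamino)benzoic acid (20 mol %), CH2Cl2, 0 °C → rt
Reagents that add atoms: acetaldehyde (the second molecule of 17, one being incorporated per acyl chain), CC=O
Why: Proposed new method: the amine forms an enamine at one CH2CHO arm of each chain, its nucleophilic carbon (the future C4') adds to one molecule of acetaldehyde per chain, two in all, and the β-hydroxy iminium ion loses water through its enamine tautomer (E1cB) to give the conjugated iminium ion, whose hydrolysis releases the E-enal and the catalyst, so that two C–C bonds become the two C4'=C5' double bonds and no ring is closed. The closest known reaction types are the secondary amine/carboxylic acid-catalysed α-methylenation and aldehyde–aldehyde condensation of aldehydes, amine-catalysed cross-aldol additions between aldehydes, and catalytic desymmetrisation of prochiral dialdehydes; new is their combination with acetaldehyde as acceptor and with selection between two like arms. Each new stereocentre (C3' of either chain) is controlled by the C2 stereocentre of the catalyst pyrrolidine: the enamines of the two arms are diastereomeric, and in the bond-forming transition state acetaldehyde approaches the face remote from the Ph2C(OSiMe3) group while C3' turns either its ester arm or its free aldehyde arm toward the electrophile, the core stereocentres being six or more bonds away and so without influence. The step needs acetaldehyde to act only as acceptor, which slow addition should secure because the catalyst then rests as the substrate enamine while the β-branched substrate aldehydes are poor acceptors. It also needs one condensation per chain, which the product should secure because the α-branched conjugated enal is a poor enamine donor and the arm left over is the one the catalyst disfavours, so that mono-adducts formed at the wrong arm are carried on to the bis-ethylidene by-product and the isomeric purity of 18 should rise with conversion. The E geometry (CH3 trans to CHO) is the thermodynamic one and should be reached through the reversible iminium manifold.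

Step 12
Reactants: 18 [(1S,2R,3R,5R)-5-(2,2-dimethyl-1,3-dioxan-5-yl)-3-{[(3S,4E)-4-formyl-3-(2-oxoethyl)hex-4-enoyl]oxy}-2-methylcyclopentyl]methyl (3S,4E)-4-formyl-3-(2-oxoethyl)hex-4-enoate
Product: 19 [(1S,2R,3R,5R)-5-(1,3-dihydroxypropan-2-yl)-3-{[(3S,4E)-4-formyl-3-(2-oxoethyl)hex-4-enoyl]oxy}-2-methylcyclopentyl]methyl (3S,4E)-4-formyl-3-(2-oxoethyl)hex-4-enoate (CNP0313563.1)
Conditions: AcOH/THF/H2O (3:1:1), rt
Reagents that add atoms: none
Why: Acid-catalysed hydrolysis of the 1,3-dioxane ketal in aqueous acetic acid, conditions under which the esters, the saturated aldehydes and the E-enals should persist and no stereocentre is labile.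

Compound list
1 | cis-cyclopent-4-ene-1,3-diyl diacetate (meso) | CC(=O)O[C@@H]1C=C[C@H](OC(C)=O)C1 | starting material
2 | (1R,4S)-4-hydroxycyclopent-2-en-1-yl acetate | O[C@@H]1C=C[C@H](OC(C)=O)C1 | intermediate
3 | dimethyl malonate | COC(=O)CC(=O)OC | starting material
4 | dimethyl 2-[(1R,4S)-4-hydroxycyclopent-2-en-1-yl]propanedioate (cis) | O[C@@H]1C=C[C@H](C(C(=O)OC)C(=O)OC)C1 | intermediate
5 | 2-[(1R,4S)-4-hydroxycyclopent-2-en-1-yl]propane-1,3-diol | O[C@@H]1C=C[C@H](C(CO)CO)C1 | intermediate
6 | (1S,4R)-4-(2,2-dimethyl-1,3-dioxan-5-yl)cyclopent-2-en-1-ol | O[C@@H]1C=C[C@H](C2COC(C)(C)OC2)C1 | intermediate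
7 | (4R)-4-(2,2-dimethyl-1,3-dioxan-5-yl)cyclopent-2-en-1-one | O=C1C=C[C@H](C2COC(C)(C)OC2)C1 | intermediate
8 | bromomagnesium 3,4-trans-4-(2,2-dimethyl-1,3-dioxan-5-yl)-3-ethenylcyclopent-1-en-1-olate | C=C[C@@H]1C=C(O[Mg]Br)C[C@H]1C2COC(C)(C)OC2 | intermediate
9 | (2R,3S,4R)-4-(2,2-dimethyl-1,3-dioxan-5-yl)-3-ethenyl-2-methylcyclopentan-1-one (all-trans) | C=C[C@@H]1[C@@H](C)C(=O)C[C@H]1C2COC(C)(C)OC2 | intermediate
10 | (1S,2R,3S,4R)-4-(2,2-dimethyl-1,3-dioxan-5-yl)-3-ethenyl-2-methylcyclopentan-1-ol (OH cis to CH3) | C=C[C@@H]1[C@@H](C)[C@@H](O)C[C@H]1C2COC(C)(C)OC2 | intermediate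
11 | ozonide of 10: the 3-(1,2,4-trioxolan-3-yl) analogue of 10, trioxolane carbon unassigned | C1(OCOO1)[C@@H]2[C@@H](C)[C@@H](O)C[C@H]2C3COC(C)(C)OC3 | intermediate
12 | (1S,2R,3S,4R)-4-(2,2-dimethyl-1,3-dioxan-5-yl)-3-(hydroxymethyl)-2-methylcyclopentan-1-ol (C1 epimer of the core diol) | OC[C@@H]1[C@@H](C)[C@@H](O)C[C@H]1C2COC(C)(C)OC2 | intermediate
13 | 2-(cyclopent-3-en-1-yl)acetic acid | OC(=O)CC1CC=CC1 | starting material
14 | [(1S,2R,3R,5R)-3-{[2-(cyclopent-3-en-1-yl)acetyl]oxy}-5-(2,2-dimethyl-1,3-dioxan-5-yl)-2-methylcyclopentyl]methyl 2-(cyclopent-3-en-1-yl)acetate | O=C(CC1CC=CC1)OC[C@@H]2[C@@H](C)[C@H](OC(=O)CC3CC=CC3)C[C@H]2C4COC(C)(C)OC4 | intermediate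
15 | bis-ozonide of 14: both cyclopentenes as 6,7,8-trioxabicyclo[3.2.1]octan-3-yl units, trioxolane carbons unassigned | O=C(CC1CC2OOC(C1)O2)OC[C@@H]3[C@@H](C)[C@H](OC(=O)CC4CC5OOC(C4)O5)C[C@H]3C6COC(C)(C)OC6 | intermediate
16 | [(1S,2R,3R,5R)-5-(2,2-dimethyl-1,3-dioxan-5-yl)-2-methyl-3-{[5-oxo-3-(2-oxoethyl)pentanoyl]oxy}cyclopentyl]methyl 5-oxo-3-(2-oxoethyl)pentanoate | O=CCC(CC=O)CC(=O)OC[C@@H]1[C@@H](C)[C@H](OC(=O)CC(CC=O)CC=O)C[C@H]1C2COC(C)(C)OC2 | intermediate
17 | acetaldehyde | CC=O | starting material
18 | [(1S,2R,3R,5R)-5-(2,2-dimethyl-1,3-dioxan-5-yl)-3-{[(3S,4E)-4-formyl-3-(2-oxoethyl)hex-4-enoyl]oxy}-2-methylcyclopentyl]methyl (3S,4E)-4-formyl-3-(2-oxoethyl)hex-4-enoate | C/C=C(/C=O)[C@@H](CC=O)CC(=O)OC[C@@H]1[C@@H](C)[C@H](OC(=O)C[C@H](CC=O)/C(C=O)=C\C)C[C@H]1C2COC(C)(C)OC2 | intermediate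
19 | [(1S,2R,3R,5R)-5-(1,3-dihydroxypropan-2-yl)-3-{[(3S,4E)-4-formyl-3-(2-oxoethyl)hex-4-enoyl]oxy}-2-methylcyclopentyl]methyl (3S,4E)-4-formyl-3-(2-oxoethyl)hex-4-enoate | C/C=C(/C=O)[C@@H](CC=O)CC(=O)OC[C@@H]1[C@@H](C)[C@H](OC(=O)C[C@H](CC=O)/C(C=O)=C\C)C[C@H]1C(CO)CO | target

Total step count: 12. Longest linear sequence: 12 steps (1 to 19); acid 13 and acetaldehyde 17 are purchased.

Steps most likely to fail

1. Step 11 (the proposed new method). Acetaldehyde may condense with itself or serve as donor toward the substrate aldehydes. The catalyst may discriminate poorly between the two arms, condensation may run on at the second arm of a chain, or the 1,5-dialdehyde units may hold the amine as a cyclic hemiaminal ether. The fallback uses known chemistry only, sets out from 12 and comes back at 18; each chain is brought in as a preformed, enantiopure, masked acid. Crotonaldehyde is α-iodinated (I2, K2CO3, DMAP cat., THF/H2O) to (2Z)-2-iodobut-2-enal F1, reduced under Luche conditions (NaBH4, CeCl3, MeOH) to (2Z)-2-iodobut-2-en-1-ol F2 and silylated (TBSCl, imidazole) to tert-butyl{[(2Z)-2-iodobut-2-en-1-yl]oxy}dimethylsilane F3. Iodine–lithium exchange (t-BuLi, Et2O, −78 °C) and trapping with 2-isopropoxy-4,4,5,5-tetramethyl-1,3,2-dioxaborolane should give, with retention of geometry, the alkenylboronate tert-butyldimethyl{[(2E)-2-(4,4,5,5-tetramethyl-1,3,2-dioxaborolan-2-yl)but-2-en-1-yl]oxy}silane F4. Rhodium-catalysed asymmetric conjugate addition of F4 to commercial 5,6-dihydro-2H-pyran-2-one ([Rh(OH)(cod)]2, the BINAP enantiomer that delivers the 4S product, aqueous KOH, dioxane) sets C3' in lactone (4S)-4-[(2E)-1-{[tert-butyl(dimethyl)silyl]oxy}but-2-en-2-yl]oxan-2-one F5. The lactone is opened with LiOH and silylated on both oxygens in the same flask (TBSCl, imidazole, DMF) to the silyl ester tert-butyldimethylsilyl (3S,4E)-4-({[tert-butyl(dimethyl)silyl]oxy}methyl)-3-(2-{[tert-butyl(dimethyl)silyl]oxy}ethyl)hex-4-enoate F6. Selective cleavage of the silyl ester (K2CO3, MeOH/H2O) gives (3S,4E)-4-({[tert-butyl(dimethyl)silyl]oxy}methyl)-3-(2-{[tert-butyl(dimethyl)silyl]oxy}ethyl)hex-4-enoic acid F7. Double Mitsunobu esterification of 12 with F7 (PPh3, DIAD, THF) should give, with the same inversion as in step 9, the tetrasilylated bis-ester of the core F8. Buffered HF·pyridine in THF at 0 °C removes the four silyl groups to give the tetraol bis-ester of the core F9, which is oxidised without storage so that the 5-hydroxy esters have no time to lactonise. Dess–Martin periodinane (NaHCO3, CH2Cl2) then oxidises the two allylic and the two saturated primary alcohols to the four aldehydes of 18.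

2. Step 9. Substitution at the hindered secondary alkoxyphosphonium ion by a weakly acidic aliphatic carboxylate may be slow, so that elimination toward C2, acylation with retention or intramolecular displacement by a still free primary hydroxyl competes and mono-ester accumulates. The fallback sets out from 12 and comes back at 14. Mitsunobu inversion with the more acidic 4-nitrobenzoic acid (PPh3, DIAD, toluene) gives [(1S,2R,3R,5R)-5-(2,2-dimethyl-1,3-dioxan-5-yl)-2-methyl-3-(4-nitrobenzoyloxy)cyclopentyl]methyl 4-nitrobenzoate F10. Methanolysis (K2CO3, MeOH) frees (1R,2R,3S,4R)-4-(2,2-dimethyl-1,3-dioxan-5-yl)-3-(hydroxymethyl)-2-methylcyclopentan-1-ol F11, the diol of natural configuration. Steglich esterification of both hydroxyls with 13 (EDC·HCl, DMAP, CH2Cl2) then proceeds with retention to 14.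

3. Step 6. Proton exchange between the magnesium enolate and the methylated ketone may scramble the enolate, leading to methylation at C5 or double methylation, and alkylation of the magnesium enolate may stall. The fallback sets out from 7 and comes back at 9, placing the methyl group before the conjugate addition. α-Iodination (I2, pyridine, CH2Cl2) gives (4S)-4-(2,2-dimethyl-1,3-dioxan-5-yl)-2-iodocyclopent-2-en-1-one F12. Suzuki–Miyaura coupling with methylboronic acid (Pd(dppf)Cl2, K2CO3, dioxane/H2O) gives (4R)-4-(2,2-dimethyl-1,3-dioxan-5-yl)-2-methylcyclopent-2-en-1-one F13. Conjugate addition of the vinyl cuprate (CH2=CHMgBr, CuI, THF, −40 °C) anti to the C4 substituent, protonation on work-up and brief equilibration at C2 with DBU should then give the all-trans ketone 9.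

Further compounds
F1 | step 11 | (2Z)-2-iodobut-2-enal | C/C=C(I)/C=O
F2 | step 11 | (2Z)-2-iodobut-2-en-1-ol | C/C=C(I)/CO
F3 | step 11 | tert-butyl{[(2Z)-2-iodobut-2-en-1-yl]oxy}dimethylsilane | C/C=C(I)/CO[Si](C)(C)C(C)(C)C
F4 | step 11 | tert-butyldimethyl{[(2E)-2-(4,4,5,5-tetramethyl-1,3,2-dioxaborolan-2-yl)but-2-en-1-yl]oxy}silane | C/C=C(/CO[Si](C)(C)C(C)(C)C)B1OC(C)(C)C(C)(C)O1
F5 | step 11 | (4S)-4-[(2E)-1-{[tert-butyl(dimethyl)silyl]oxy}but-2-en-2-yl]oxan-2-one | O=C1C[C@H](CCO1)/C(CO[Si](C)(C)C(C)(C)C)=C\C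
F6 | step 11 | tert-butyldimethylsilyl (3S,4E)-4-({[tert-butyl(dimethyl)silyl]oxy}methyl)-3-(2-{[tert-butyl(dimethyl)silyl]oxy}ethyl)hex-4-enoate | CC(C)(C)[Si](C)(C)OC(=O)C[C@H](CCO[Si](C)(C)C(C)(C)C)/C(CO[Si](C)(C)C(C)(C)C)=C\C
F7 | step 11 | (3S,4E)-4-({[tert-butyl(dimethyl)silyl]oxy}methyl)-3-(2-{[tert-butyl(dimethyl)silyl]oxy}ethyl)hex-4-enoic acid | OC(=O)C[C@H](CCO[Si](C)(C)C(C)(C)C)/C(CO[Si](C)(C)C(C)(C)C)=C\C
F8 | step 11 | tetrasilylated bis-ester of the core (as in 14) with two (3S,4E)-4-(silyloxymethyl)-3-(2-silyloxyethyl)hex-4-enoyl groups, silyl = tert-butyldimethylsilyl | C/C=C(/CO[Si](C)(C)C(C)(C)C)[C@@H](CCO[Si](C)(C)C(C)(C)C)CC(=O)OC[C@@H]1[C@@H](C)[C@H](OC(=O)C[C@H](CCO[Si](C)(C)C(C)(C)C)/C(CO[Si](C)(C)C(C)(C)C)=C\C)C[C@H]1C2COC(C)(C)OC2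
F9 | step 11 | tetraol bis-ester of the core (as in 14) with two (3S,4E)-4-(hydroxymethyl)-3-(2-hydroxyethyl)hex-4-enoyl groups | C/C=C(/CO)[C@@H](CCO)CC(=O)OC[C@@H]1[C@@H](C)[C@H](OC(=O)C[C@H](CCO)/C(CO)=C\C)C[C@H]1C2COC(C)(C)OC2
F10 | step 9 | [(1S,2R,3R,5R)-5-(2,2-dimethyl-1,3-dioxan-5-yl)-2-methyl-3-(4-nitrobenzoyloxy)cyclopentyl]methyl 4-nitrobenzoate | O=C(c1ccc(cc1)[N+](=O)[O-])OC[C@@H]2[C@@H](C)[C@H](OC(=O)c3ccc(cc3)[N+](=O)[O-])C[C@H]2C4COC(C)(C)OC4
F11 | step 9 | (1R,2R,3S,4R)-4-(2,2-dimethyl-1,3-dioxan-5-yl)-3-(hydroxymethyl)-2-methylcyclopentan-1-ol | OC[C@@H]1[C@@H](C)[C@H](O)C[C@H]1C2COC(C)(C)OC2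
F12 | step 6 | (4S)-4-(2,2-dimethyl-1,3-dioxan-5-yl)-2-iodocyclopent-2-en-1-one | O=C1C(I)=C[C@H](C2COC(C)(C)OC2)C1
F13 | step 6 | (4R)-4-(2,2-dimethyl-1,3-dioxan-5-yl)-2-methylcyclopent-2-en-1-one | O=C1C(C)=C[C@H](C2COC(C)(C)OC2)C1
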